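## Retrosynthetic overview

1. Target ⇐ the C4‑hydroxymethyl decalin (alcohol → acid); no C–C bond is made after ring formation.
2. Ring A, then ring B, in one operation ⇐ titanocene‑triggered radical bicyclization (bonds C4–C5 and C9–C10) of an acyclic C22 epoxy tetraene acetate that already holds every carbon, both E alkenes, the diene and the C6 acetate, whose single stereocentre steers the fold.
3. Epoxide ⇐ methyl ketone + sulfur ylide; diene ⇐ SO2 loss from a 2‑alkyl‑3‑methyl‑3‑sulfolene; C6 carbinol ⇐ asymmetric Nozaki–Hiyama–Kishi union (C5–C6) of an E alkenyl iodide with a β,γ‑unsaturated aldehyde.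
4. Aldehyde ⇐ but‑3‑yn‑1‑ol + 3‑methyl‑3‑sulfolene; iodide ⇐ hex‑5‑ynenitrile (two carboaluminations set both E trisubstituted alkenes).

Assumption: positions are given in labdane numbering (C4 carries CH3 and CO2H, C10 the angular CH3); the SMILES is read as the (4S,5S,6R,9R,10S) enantiomer with CO2H, OAc and the side chain all equatorial; compound numbers follow the forward steps.

## Route

Step 1
Reactants: 1 but-3-yn-1-ol
Product: 4 (2E)-3-methylpent-2-ene-1,5-diol, via alkenylalane 2 (not isolated), via lithium alkenylalanate 3 (not isolated)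
Conditions: Me3Al (3 equiv), Cp2ZrCl2 (0.25 equiv), CH2Cl2, 0 °C to rt; n-BuLi, THF, −78 °C; (CH2O)n, rt; aqueous work-up
Reagents that add atoms: trimethylaluminium C[Al](C)C; formaldehyde (from paraformaldehyde) C=O
Why: Negishi zirconium-catalysed carboalumination adds CH3 and Al syn across the terminal alkyne with CH3 on the internal carbon, and the alanate is hydroxymethylated with retention, so the C8=C9 alkene is E.

Step 2
Reactants: 4 (2E)-3-methylpent-2-ene-1,5-diol
Product: 5 (3E)-5-bromo-3-methylpent-3-en-1-ol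
Conditions: NBS, Me2S, CH2Cl2, −20 to 0 °C
Reagents that add atoms: N-bromosuccinimide O=C1CCC(=O)N1Br
Why: Corey–Kim halogenation activates the allylic hydroxyl far faster than the saturated primary one, and bromide displaces it by SN2 without allylic shift.

Step 3
Reactants: 5 (3E)-5-bromo-3-methylpent-3-en-1-ol; 6 3-methyl-2,5-dihydrothiophene 1,1-dioxide (3-methyl-3-sulfolene)
Product: 8 2-[(2E)-5-hydroxy-3-methylpent-2-en-1-yl]-3-methyl-2,5-dihydrothiophene 1,1-dioxide (racemic), via 2-lithiosulfolene 7 (not isolated)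
Conditions: LiHMDS (2.2 equiv, added to 5 + 6; the first equivalent holds the hydroxyl as its lithium salt), THF/HMPA, −78 °C
Reagents that add atoms: none
Why: α-Sulfonyl carbanion alkylation: 3-methyl-3-sulfolene, deprotonated at −78 °C in the presence of a reactive allylic bromide, is alkylated at C2 before it can ring-open, and the new racemic ring centre is erased in step 8.

Step 4
Reactants: 8 2-[(2E)-5-hydroxy-3-methylpent-2-en-1-yl]-3-methyl-2,5-dihydrothiophene 1,1-dioxide
Product: 9 (3E)-3-methyl-5-(3-methyl-1,1-dioxo-2,5-dihydrothiophen-2-yl)pent-3-enal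
Conditions: Dess–Martin periodinane, pyridine, CH2Cl2, 0 °C; used crude
Reagents that add atoms: none
Why: Dess–Martin oxidation under buffered non-basic conditions gives the β,γ-unsaturated aldehyde without moving the alkene into conjugation.

Step 5
Reactants: 10 hex-5-ynenitrile
Product: 12 (5E)-6-iodo-5-methylhex-5-enenitrile, via cyanoalkenylalane 11 (not isolated)
Conditions: Me3Al (3 equiv), Cp2ZrCl2 (0.3 equiv), ClCH2CH2Cl, rt; then I2, THF, −30 °C
Reagents that add atoms: trimethylaluminium C[Al](C)C; iodine II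
Why: Negishi carboalumination (the nitrile only binds one equivalent of Me3Al at rt) followed by iodinolysis with retention gives the E alkenyl iodide that becomes C5=C10.

Step 6
Reactants: 12 (5E)-6-iodo-5-methylhex-5-enenitrile
Product: 14 (7E)-8-iodo-7-methyloct-7-en-2-one, via magnesium ketimide 13 (not isolated)
Conditions: MeMgBr (3 equiv), Et2O/toluene, 60 °C; then 1 M HCl, 0 °C
Reagents that add atoms: methylmagnesium bromide C[Mg]Br; water O
Why: Grignard addition to a nitrile stops at the magnesium ketimide, which is hydrolysed to the methyl ketone, while the alkenyl iodide is inert to MeMgBr.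

Step 7
Reactants: 14 (7E)-8-iodo-7-methyloct-7-en-2-one; 9 (3E)-3-methyl-5-(3-methyl-1,1-dioxo-2,5-dihydrothiophen-2-yl)pent-3-enal
Product: 16 (6E,8R,10E)-8-hydroxy-6,10-dimethyl-12-(3-methyl-1,1-dioxo-2,5-dihydrothiophen-2-yl)dodeca-6,10-dien-2-one, via alkenylchromium dichloride 15 (not isolated)
Conditions: CrCl2 (3 equiv), NiCl2 (2 mol%), chiral (oxazolinyl)aryl methanesulfonamide ligand (enantiomer matched to the R carbinol), Et3N, THF, rt
Reagents that add atoms: none
Why: Asymmetric Nozaki–Hiyama–Kishi reaction: CrCl2 (divalent chromium, nickel co-catalysis) turns the iodide into an alkenylchromium that adds only to the aldehyde (methyl ketone and sulfone untouched) with retention of the E alkene, and the chromium-bound sulfonamide ligand selects the aldehyde face that gives the 6R carbinol.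

Step 8
Reactants: 16 (6E,8R,10E)-8-hydroxy-6,10-dimethyl-12-(3-methyl-1,1-dioxo-2,5-dihydrothiophen-2-yl)dodeca-6,10-dien-2-one
Product: 18 (6E,8R,10E,13E)-6,10,14-trimethyl-2-oxohexadeca-6,10,13,15-tetraen-8-yl acetate, via sulfolene acetate 17 (not isolated)
Conditions: Ac2O, DMAP (cat.), pyridine, rt; then 115 °C
Reagents that add atoms: acetic anhydride CC(=O)OC(C)=O
Why: DMAP-catalysed acetylation is followed in the same flask by thermal cheletropic loss of SO2, whose disrotatory opening turns the 2-substituent outward and gives the 12E diene.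

Step 9
Reactants: 18 (6E,8R,10E,13E)-6,10,14-trimethyl-2-oxohexadeca-6,10,13,15-tetraen-8-yl acetate
Product: 19 (4E,6R,8E,11E)-4,8,12-trimethyl-1-(2-methyloxiran-2-yl)tetradeca-4,8,11,13-tetraen-6-yl acetate (both epoxide epimers)
Conditions: Me3S+ I−, KHMDS, THF, −10 to 0 °C
Reagents that add atoms: trimethylsulfonium iodide C[S+](C)C.[I-]
Why: Corey–Chaykovsky epoxidation: the sulfonium ylide adds to the ketone much faster than to the acetate, and the uncontrolled epoxide centre does not matter because it becomes a planar radical in step 10.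

Step 10
Reactants: 19 (4E,6R,8E,11E)-4,8,12-trimethyl-1-(2-methyloxiran-2-yl)tetradeca-4,8,11,13-tetraen-6-yl acetate
Product: 21 [(1S,4aS,5R,8R,8aS)-1-(hydroxymethyl)-1,4a-dimethyl-6-methylidene-5-[(2E)-3-methylpenta-2,4-dien-1-yl]decahydronaphthalen-8-yl] acetate, via trimethylsilyl ether 20 (not isolated)
Conditions: Cp2TiCl2 (0.2 equiv), Mn dust, Me3SiCl, 2,4,6-collidine, THF (5 mM, slow addition), rt; then dilute HCl, THF, 0 °C
Reagents that add atoms: none
Why: Titanocene-mediated radical epoxypolyene cyclization (Nugent–RajanBabu opening by Cp2TiCl, trivalent titanium, in the catalytic Cuerva–Oltra mode): the tertiary C4 radical closes 6-endo onto C5 and the C10 radical 6-endo onto C9 through a chair–chair fold in which H6 eclipses C5=C10 (allylic 1,3-strain with the C20 methyl), C4 enters anti to C7 and the acetate sits equatorial, so 6R fixes 5S and 10S (trans fusion), the E C8=C9 alkene gives 9R (equatorial side chain), the bulky titanoxymethyl group takes the equatorial site at C4 (4S, methyl axial), and titanium-assisted loss of a C17 hydrogen from the C8 radical gives the exocyclic alkene.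

Step 11
Reactants: 21 [(1S,4aS,5R,8R,8aS)-1-(hydroxymethyl)-1,4a-dimethyl-6-methylidene-5-[(2E)-3-methylpenta-2,4-dien-1-yl]decahydronaphthalen-8-yl] acetate
Product: 23 (1S,4aS,5R,8R,8aS)-8-acetoxy-1,4a-dimethyl-6-methylidene-5-[(2E)-3-methylpenta-2,4-dien-1-yl]decahydronaphthalene-1-carboxylic acid (CNP0240327.3), via aldehyde 22 (not isolated)
Conditions: AZADO (5 mol%), PhI(OAc)2, CH2Cl2, rt; then t-BuOH/H2O, NaClO2, NaH2PO4, 2-methylbut-2-ene (excess), 0 °C to rt
Reagents that add atoms: sodium chlorite [Na+].[O-]Cl=O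
Why: Nitroxyl-catalysed oxidation of the hindered neopentyl alcohol to the aldehyde and Pinnick oxidation in the same flask (the alkene scavenger protects the diene and the methylidene) give the acid without touching a stereocentre or the acetate.

## Compound list

1 | but-3-yn-1-ol | C#CCCO | starting material
2 | dimethyl[(1E)-4-(dimethylalumanyloxy)-2-methylbut-1-en-1-yl]alumane | C[Al](C)/C=C(\C)CCO[Al](C)C | intermediate
3 | lithium butyl(dimethyl)alanate of 2 | [Li+].CCCC[Al-](C)(C)/C=C(\C)CCO[Al](C)C | intermediate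
4 | (2E)-3-methylpent-2-ene-1,5-diol | OC/C=C(\C)CCO | intermediate
5 | (3E)-5-bromo-3-methylpent-3-en-1-ol | BrC/C=C(\C)CCO | intermediate
6 | 3-methyl-2,5-dihydrothiophene 1,1-dioxide (3-methyl-3-sulfolene) | CC1=CCS(=O)(=O)C1 | starting material
7 | 2-lithio-3-methyl-2,5-dihydrothiophene 1,1-dioxide | [Li]C1C(C)=CCS1(=O)=O | intermediate
8 | 2-[(2E)-5-hydroxy-3-methylpent-2-en-1-yl]-3-methyl-2,5-dihydrothiophene 1,1-dioxide (racemic) | OCC/C(C)=C/CC1C(C)=CCS1(=O)=O | intermediate
9 | (3E)-3-methyl-5-(3-methyl-1,1-dioxo-2,5-dihydrothiophen-2-yl)pent-3-enal (racemic) | O=CC/C(C)=C/CC1C(C)=CCS1(=O)=O | intermediate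
10 | hex-5-ynenitrile | C#CCCCC#N | starting material
11 | [(1E)-5-cyano-2-methylpent-1-en-1-yl]dimethylalumane | C[Al](C)/C=C(\C)CCCC#N | intermediate
12 | (5E)-6-iodo-5-methylhex-5-enenitrile | I/C=C(\C)CCCC#N | intermediate
13 | N-bromomagnesio ketimine of 14 | CC(=N[Mg]Br)CCC/C(C)=C/I | intermediate
14 | (7E)-8-iodo-7-methyloct-7-en-2-one | CC(=O)CCC/C(C)=C/I | intermediate
15 | [(1E)-2-methyl-7-oxooct-1-en-1-yl]chromium dichloride | CC(=O)CCC/C(C)=C/[Cr](Cl)Cl | intermediate
16 | (6E,8R,10E)-8-hydroxy-6,10-dimethyl-12-(3-methyl-1,1-dioxo-2,5-dihydrothiophen-2-yl)dodeca-6,10-dien-2-one (1:1 epimers at the sulfolene carbon) | CC(=O)CCC/C(C)=C/[C@H](O)C/C(C)=C/CC1C(C)=CCS1(=O)=O | intermediate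
17 | (6E,8R,10E)-6,10-dimethyl-12-(3-methyl-1,1-dioxo-2,5-dihydrothiophen-2-yl)-2-oxododeca-6,10-dien-8-yl acetate (1:1 epimers at the sulfolene carbon) | CC(=O)CCC/C(C)=C/[C@H](OC(C)=O)C/C(C)=C/CC1C(C)=CCS1(=O)=O | intermediate
18 | (6E,8R,10E,13E)-6,10,14-trimethyl-2-oxohexadeca-6,10,13,15-tetraen-8-yl acetate | CC(=O)CCC/C(C)=C/[C@H](OC(C)=O)C/C(C)=C/C/C=C(\C)C=C | intermediate
19 | (4E,6R,8E,11E)-4,8,12-trimethyl-1-(2-methyloxiran-2-yl)tetradeca-4,8,11,13-tetraen-6-yl acetate (both epoxide epimers) | CC1(CCC/C(C)=C/[C@H](OC(C)=O)C/C(C)=C/C/C=C(\C)C=C)CO1 | intermediate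
20 | trimethylsilyl ether of 21 | C=C/C(C)=C/C[C@@H]1C(=C)C[C@@H](OC(C)=O)[C@H]2[C@@]1(C)CCC[C@]2(C)CO[Si](C)(C)C | intermediate
21 | [(1S,4aS,5R,8R,8aS)-1-(hydroxymethyl)-1,4a-dimethyl-6-methylidene-5-[(2E)-3-methylpenta-2,4-dien-1-yl]decahydronaphthalen-8-yl] acetate | C=C/C(C)=C/C[C@@H]1C(=C)C[C@@H](OC(C)=O)[C@H]2[C@@]1(C)CCC[C@]2(C)CO | intermediate
22 | [(1S,4aS,5R,8R,8aS)-1-formyl-1,4a-dimethyl-6-methylidene-5-[(2E)-3-methylpenta-2,4-dien-1-yl]decahydronaphthalen-8-yl] acetate | C=C/C(C)=C/C[C@@H]1C(=C)C[C@@H](OC(C)=O)[C@H]2[C@@]1(C)CCC[C@]2(C)C=O | intermediate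
23 | (1S,4aS,5R,8R,8aS)-8-acetoxy-1,4a-dimethyl-6-methylidene-5-[(2E)-3-methylpenta-2,4-dien-1-yl]decahydronaphthalene-1-carboxylic acid | C=C/C(C)=C/C[C@@H]1C(=C)C[C@@H](OC(C)=O)[C@H]2[C@@]1(C)CCC[C@]2(C)C(=O)O | target

## Count and risks

Total steps: 11. Longest linear sequence: 9 (steps 1–4, then 7–11); steps 5–6 form the second branch.

**Step 10 (bicyclization).** The stereochemical outcome is a prediction, not a precedent for this substrate. Open points are the C4 ratio (equatorial CH2O–Ti against CH3), the C5 face, and capture of the radicals by the free diene; the relative configuration would be read at 21 by NOE. The fallback below cures only diene capture, not a wrong C4 or C5 sense. Fallback, from 16 back to 21, keeps the diene masked through the radical step. Alcohol 16 is acetylated at room temperature and 17 is isolated. Corey–Chaykovsky methylenation at −20 °C gives the sulfolene-bearing epoxy acetate F1. The titanocene cyclization under the step-10 conditions gives the bicyclic sulfolene silyl ether F2 and, after acid work-up, the bicyclic sulfolene alcohol F3. Heating F3 (toluene, NaHCO3, 110 °C) expels SO2 and gives 21.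

**Step 7 (asymmetric coupling).** The enantioselectivity with this iodide/aldehyde pair may be insufficient. Fallback, from 14 (with 9) back to 16, is resolution instead of asymmetric induction. Ligand-free CrCl2/NiCl2 coupling in DMSO gives the racemic allylic alcohol F4. Sharpless kinetic resolution (Ti(OiPr)4, L-(+)-diisopropyl tartrate, t-BuOOH, CH2Cl2, −20 °C, about 55% conversion) consumes the S enantiomer as the epoxy alcohol F5 and leaves 16.

**Step 3 (sulfolene alkylation).** C5- instead of C2-alkylation, or interference by the free hydroxyl, would spoil it. Fallback, from 5 back to 18, builds the diene by allyl–alkenyl coupling. But-1-en-3-yne is carboaluminated (Me3Al, Cp2ZrCl2) to the dienylalane F6. F6 is coupled with 5 (Pd(PPh3)4, zerovalent palladium, THF; one extra equivalent of Me3Al covers the hydroxyl) to give the trienol F7. Dess–Martin oxidation gives the trienal F8, the step-7 coupling with 14 gives the dienyl alcohol F9, and acetylation at room temperature gives 18.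

## Further compounds

F1 | step 10 | (4E,6R,8E)-4,8-dimethyl-10-(3-methyl-1,1-dioxo-2,5-dihydrothiophen-2-yl)-1-(2-methyloxiran-2-yl)deca-4,8-dien-6-yl acetate | CC1(CCC/C(C)=C/[C@H](OC(C)=O)C/C(C)=C/CC2C(C)=CCS2(=O)=O)CO1
F2 | step 10 | trimethylsilyl ether of F3 | O=S3(=O)CC=C(C)C3C[C@@H]1C(=C)C[C@@H](OC(C)=O)[C@H]2[C@@]1(C)CCC[C@]2(C)CO[Si](C)(C)C
F3 | step 10 | analogue of 21 with the diene masked: C9 carries a (3-methyl-1,1-dioxo-2,5-dihydrothiophen-2-yl)methyl group | O=S3(=O)CC=C(C)C3C[C@@H]1C(=C)C[C@@H](OC(C)=O)[C@H]2[C@@]1(C)CCC[C@]2(C)CO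
F4 | step 7 | racemic (6E,10E)-8-hydroxy-6,10-dimethyl-12-(3-methyl-1,1-dioxo-2,5-dihydrothiophen-2-yl)dodeca-6,10-dien-2-one | CC(=O)CCC/C(C)=C/C(O)C/C(C)=C/CC1C(C)=CCS1(=O)=O
F5 | step 7 | 5-{(2R,3R)-3-[(1S,3E)-1-hydroxy-3-methyl-5-(3-methyl-1,1-dioxo-2,5-dihydrothiophen-2-yl)pent-3-en-1-yl]-2-methyloxiran-2-yl}pentan-2-one | CC(=O)CCC[C@@]1(C)O[C@@H]1[C@@H](O)C/C(C)=C/CC2C(C)=CCS2(=O)=O
F6 | step 3 | dimethyl[(1E)-2-methylbuta-1,3-dien-1-yl]alumane | C[Al](C)/C=C(\C)C=C
F7 | step 3 | (3E,6E)-3,7-dimethylnona-3,6,8-trien-1-ol | OCC/C(C)=C/C/C=C(\C)C=C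
F8 | step 3 | (3E,6E)-3,7-dimethylnona-3,6,8-trienal | O=CC/C(C)=C/C/C=C(\C)C=C
F9 | step 3 | (6E,8R,10E,13E)-8-hydroxy-6,10,14-trimethylhexadeca-6,10,13,15-tetraen-2-one | CC(=O)CCC/C(C)=C/[C@H](O)C/C(C)=C/C/C=C(\C)C=C
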